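Late times carry the comparison: zeta and beta hold the same starting material and precatalyst loading but very different second substrate, and both were read at 4.00 h, 5.00 h and 6.00 h.

| setting | zeta | beta | west | east | south | north-west | south-west |
|---|---|---|---|---|---|---|---|
| starting material | 0.20 M | 0.20 M | 0.20 M | 0.20 M | 0.20 M | 0.20 M | 0.20 M |
| second substrate | 0.31 equiv | 6.2 equiv | 0.250 equiv | 0.500 equiv | 1.00 equiv | 2.00 equiv | 4.00 equiv |
| precatalyst | 0.089 mol% | 0.089 mol% | 0.089 mol% | 0.089 mol% | 0.089 mol% | 0.089 mol% | 0.089 mol% |
| remark | run made earlier | run made earlier |  |  |  |  |  |
| time |  |  | 12 h | 12 h | 12 h | 12 h | 12 h |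

| run | time / h | target / % | starting material / % |
|---|---|---|---|
| zeta | 0.833 | 1.1 | 97.9 |
| zeta | 1.50 | 1.7 | 100.2 |
| zeta | 2.50 | 2.8 | 97.1 |
| zeta | 3.00 | 6.3 | 93.7 |
| zeta | 4.00 | 10.5 | 90.6 |
| zeta | 5.00 | 13.8 | 86.8 |
| zeta | 6.00 | 18.4 | 82.1 |
| beta | 0.333 | 0.3 | 98.1 |
| beta | 1.00 | 0.3 | 99.4 |
| beta | 1.50 | 0 | 99.4 |
| beta | 2.50 | 0 | 99.9 |
| beta | 4.00 | 1.5 | 97.4 |
| beta | 5.00 | 0.7 | 97.6 |
| beta | 6.00 | 1.7 | 97.2 |

(readings scatter by 1 percentage point)

- in percentages every species weighs as the starting material in it: one homo dimer counts as two
- steps under discussion: starting material + free catalyst <-> catalyst intermediate A; catalyst intermediate A -> free catalyst + target; second substrate + free catalyst <-> catalyst intermediate B; catalyst intermediate B -> free catalyst + second product; 2 starting material -> homo dimer; precatalyst -> free catalyst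
- "hardly changes" means that all values lie within two and a half points (for a concentration: within two and a half percent of the largest)

- amount of target at the end, in percent of the starting material charged for west, east, south, north-west, south-west, in this order
- the course of these numbers from the first flask to the last (rises, then falls / hardly changes / rises all the way / falls, then rises / falls all the way)

How strongly does second substrate hold target back? Summed over those three times, target in zeta stands to target in beta as 10.9 to one. Dividing the two takes time out, provided both flasks free their catalyst on one clock. Each beta reading carries a scatter of 1 percentage point, so this ratio is a rough reading.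

What charge does that ratio mean? The reckoning made here assumes competitive inhibition: target at a given time goes as one over one plus equivalents divided by a fixed charge. The ratio then makes 0.282 equiv the half-suppression charge, the amount of second substrate at which this rule puts target at half of the value it gives for no second substrate at that time.

How far does the clock carry by 12 h? In zeta, from 3.00 h to 6.00 h, twice the time, target grows by a factor 2.92. This reckoning applies that factor once more to zeta's 18.4 %, then rescales by the rule from zeta's charge to each flask's. With 53.7 % as the estimated base for zeta, it gives 59.8 %, 40.7 %, 24.8 %, 13.9 % and 7.43 %, so this estimate puts south-west lower than west.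

The forecast reads 43 %, 36 %, 21 %, 6 % and 4 %, and its course falls all the way. Its grounds are a slow start in zeta read as “the second substrate holding the catalyst and being consumed first”. For north-west it stands lower than this reckoning.

The flasks give 57.9 %, 47.2 %, 34.2 %, 21.9 % and 12.8 %; the row falls all the way.

    starting material + free catalyst ⇌ catalyst intermediate A (K = 4.62 L mol⁻¹, k = 486 L mol⁻¹ min⁻¹)
    catalyst intermediate A → free catalyst + target (k = 9.94 min⁻¹)
    second substrate + free catalyst ⇌ catalyst intermediate B (K = 160 L mol⁻¹, k = 16.0 L mol⁻¹ min⁻¹)
    catalyst intermediate B → free catalyst + second product (k = 0.895 min⁻¹)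
    2 starting material → homo dimer (k = 1.07 × 10⁻⁵ L mol⁻¹ min⁻¹)
    precatalyst → free catalyst (k = 0.00137 min⁻¹)

At 12.0 h precatalyst stands at 37.3 % of the catalyst charged in west and at 37.3 % in south-west. The half-suppression charge divides west's 57.9 % by 8.05 and gives 7.19 % for south-west. South-west holds 12.8 %.

(The data are calculated for an exercise; scatter was added.)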